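**Retrosynthetic overview**

1. Target 19 ⇐ pentabenzyl ether 18 ⇐ bis(thioester) 12 + arylboronic acid 17: the two 2,4-dihydroxybenzoyl groups are the same aryl ketone and are made together by a twofold acyl cross-coupling.
2. 12 ⇐ (2S,3S)-2-aryl-2,3-dihydrobenzofuran-3-carboxylate 8 ⇐ (2S)-flavanone 5: the C3a–C3 bond is made by an oxidative 1,2-aryl shift, a one-carbon ring contraction that deletes C4 from the pyranone ring and leaves it as the exocyclic ester carbon on C3.
3. Enabling feature: the acyl carbon hangs on C3, next to aryl carbon C3a, and O1–C2 is a benzylic aryl ether. The unit C3a–C3H–C(=O) is thus the rearranged form of an aryl ketone C4a–C4(=O)–C3H2, so the five-membered ring (O1, C2, C3, C3a, C7a) maps onto the six-membered ring (O1, C2, C3, C4, C4a, C8a) of a chroman-4-one.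
4. 5 ⇐ chromone 3 + arylboronic acid 4 (catalytic asymmetric conjugate arylation sets C2); 3 ⇐ 6-bromochromone 1 + zinc homoenolate 2.
5. Ring order: the pyranone ring is bought with the chromone, saturated at C2 in step 2 and contracted to the dihydrofuran in step 3; no other ring is formed.

Key step: step 3

Assumption: with the (R)-antipode of the pyridine–oxazoline ligand the aryl group is taken to add to the Re face of chromone C2, giving the (2S)-flavanone; if the sense of induction is the reverse, the (S)-ligand is used and nothing else changes.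

**Route**

Step 1
Reactants: 1 6-bromo-4H-chromen-4-one; 2 (3-ethoxy-3-oxopropyl)zinc bromide (0.5 M in THF)
Product: 3 ethyl 3-(4-oxo-4H-chromen-6-yl)propanoate
Conditions: Pd(OAc)2 (2 mol %), SPhos (4 mol %), THF, rt to 50 °C
Reagents that add atoms: none
Why: Negishi cross-coupling, in which zerovalent palladium inserts into the C6–Br bond, the primary alkylzinc transmetalates and the bulky biarylphosphine makes reductive elimination faster than β-hydride elimination, while the mild zinc homoenolate should leave the chromone enone and carbonyl untouched; no stereocentre is formed.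

Step 2
Reactants: 3 ethyl 3-(4-oxo-4H-chromen-6-yl)propanoate; 4 [4-(acetyloxy)phenyl]boronic acid
Product: 5 ethyl 3-[(2S)-2-[4-(acetyloxy)phenyl]-4-oxo-3,4-dihydro-2H-chromen-6-yl]propanoate
Conditions: Pd(OCOCF3)2 (5 mol %), (R)-t-BuPyOx [(R)-4-tert-butyl-2-(pyridin-2-yl)-4,5-dihydro-1,3-oxazole] (6 mol %), NH4PF6 (30 mol %), H2O (5 equiv), ClCH2CH2Cl, 60 °C
Reagents that add atoms: none
Why: Catalytic asymmetric 1,4-addition of an arylboronic acid to a chromone (Hayashi–Miyaura-type addition, here with a cationic divalent palladium pyridine–oxazoline catalyst), in which ligand-controlled carbopalladation of C2=C3 on the Re face of C2 sets the (2S) centre and water protonates the palladium enolate without any base, so the flavanone should not racemise by retro-oxa-Michael opening and the aryl acetate and ethyl ester should persist.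

Step 3
Reactants: 5 ethyl 3-[(2S)-2-[4-(acetyloxy)phenyl]-4-oxo-3,4-dihydro-2H-chromen-6-yl]propanoate
Product: 8 ethyl 3-[(2S,3S)-2-[4-(acetyloxy)phenyl]-3-(methoxycarbonyl)-2,3-dihydro-1-benzofuran-5-yl]propanoate, via enol ether 6 (not isolated), via trans C3 iodane 7 (not isolated)
Conditions: PhI(OAc)2 (1.2 equiv), H2SO4 (cat.), HC(OMe)3, 0 °C to rt; aq. NaHCO3
Reagents that add atoms: trimethyl orthoformate, COC(OC)OC; water (work-up), O
Why: Oxidative 1,2-aryl shift of a flavanone induced by trivalent iodine: acid and orthoformate turn the C4 ketone into its ketal and the enol ether 6, the electrophilic iodine adds to C3 on the face opposite the C2 aryl group while methanol caps C4 to give the trans iodane 7, and the fused aryl carbon C4a then migrates from C4 to C3 as iodobenzene (monovalent iodine, an exceptional leaving group) departs, leaving a dimethoxycarbenium ion at the extruded C4 that is hydrolysed to the methyl ester. The closest known reaction type is exactly this ring contraction of flavanones to methyl trans-2-aryl-2,3-dihydrobenzofuran-3-carboxylates with hypervalent iodine or Tl(NO3)3 in trimethyl orthoformate, the cyclic counterpart of the aryl alkyl ketone to arylacetate rearrangement. The five-membered ring (O1, C2, C3, C3a, C7a) is closed by the new C3a–C3 bond in a 3-exo-tet attack of the aromatic ipso carbon on C3 (bridged phenonium ion) followed by cleavage of the old C4–C4a bond, so that one carbon leaves the ring. C2 is not touched and keeps the S configuration from step 2, and C3 is set by substrate control, because the equatorial C3–I bond of 7 is antiperiplanar to C4–C4a and the shift inverts C3, which places the ester trans to the C2 aryl group (2S,3S), also the thermodynamically preferred arrangement. The step needs chemoselectivity for migration of C4a over migration of the C2 aryl group (isoflavone formation) and over dehydrogenation (flavone), and site selectivity for C3 over the side chain: the acetoxy group keeps ring B a poor migrating group, the two ketal oxygens stabilise the cation that only the ring contraction creates, and the side chain carries an ester and no enolisable ketone.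

Step 4
Reactants: 8 ethyl 3-[(2S,3S)-2-[4-(acetyloxy)phenyl]-3-(methoxycarbonyl)-2,3-dihydro-1-benzofuran-5-yl]propanoate
Product: 10 ethyl 3-[(2S,3S)-2-[4-(benzyloxy)phenyl]-3-(methoxycarbonyl)-2,3-dihydro-1-benzofuran-5-yl]propanoate, via phenol 9 (not isolated)
Conditions: pyrrolidine (1.1 equiv), DMF, 0 °C to rt; then K2CO3 (2 equiv), BnBr (1.5 equiv), rt
Reagents that add atoms: benzyl bromide, BrCc1ccccc1
Why: Chemoselective aminolysis of the phenolic acetate (alkyl esters react far more slowly) followed by Williamson ether synthesis exchanges the electron-poor acetate, needed only to hold ring B back in step 3, for a benzyl ether that survives saponification and blocks the base-induced quinone-methide opening of the dihydrofuran that a free 4-hydroxyphenyl group at C2 would allow; at room temperature O-benzylation of the phenoxide should outrun that opening, and no stereocentre is affected.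

Step 5
Reactants: 10 ethyl 3-[(2S,3S)-2-[4-(benzyloxy)phenyl]-3-(methoxycarbonyl)-2,3-dihydro-1-benzofuran-5-yl]propanoate
Product: 11 (2S,3S)-2-[4-(benzyloxy)phenyl]-5-(2-carboxyethyl)-2,3-dihydro-1-benzofuran-3-carboxylic acid
Conditions: LiOH·H2O (5 equiv), THF/MeOH/H2O, 0 °C to rt; then 1 M HCl
Reagents that add atoms: lithium hydroxide, [Li+].[OH-]
Why: Saponification of both alkyl esters (any methyl/ethyl exchange in step 3 is immaterial here), in which the benzyl-protected ring B cannot form a quinone methide, β-elimination of O1 from a C3 enolate is the stereoelectronically disfavoured reverse of a 5-endo-trig closure, and reversible enolisation at C3 returns the thermodynamically favoured trans acid, so (2S,3S) should be kept.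

Step 6
Reactants: 11 (2S,3S)-2-[4-(benzyloxy)phenyl]-5-(2-carboxyethyl)-2,3-dihydro-1-benzofuran-3-carboxylic acid
Product: 12 S-(4-methylphenyl) (2S,3S)-2-[4-(benzyloxy)phenyl]-5-{3-[(4-methylphenyl)sulfanyl]-3-oxopropyl}-2,3-dihydro-1-benzofuran-3-carbothioate
Conditions: 4-MeC6H4SH (2.5 equiv), EDC·HCl (2.6 equiv), DMAP (0.2 equiv), CH2Cl2, 0 °C to rt
Reagents that add atoms: 4-methylbenzenethiol, Cc1ccc(S)cc1
Why: Carbodiimide/DMAP (Steglich-type) thioesterification of both acids gives the S-aryl thioesters needed for a base-free ketone synthesis; C2 is untouched and C3, if it enolises through the acylpyridinium, should re-form the trans isomer.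

Step 7
Reactants: 13 4-bromobenzene-1,3-diol
Product: 14 2,4-bis(benzyloxy)-1-bromobenzene
Conditions: BnBr (2.3 equiv), K2CO3 (3 equiv), DMF, 50 °C
Reagents that add atoms: benzyl bromide, BrCc1ccccc1
Why: Twofold Williamson ether synthesis on the two phenols; the aryl bromide is inert to carbonate.

Step 8
Reactants: 14 2,4-bis(benzyloxy)-1-bromobenzene
Product: 17 [2,4-bis(benzyloxy)phenyl]boronic acid, via aryllithium 15 (not isolated), via borate complex 16 (not isolated)
Conditions: n-BuLi (1.05 equiv), THF, −78 °C; B(OiPr)3 (1.5 equiv), −78 °C to rt; 1 M HCl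
Reagents that add atoms: triisopropyl borate, CC(C)OB(OC(C)C)OC(C)C; water, O
Why: Bromine–lithium exchange at −78 °C gives aryllithium 15 at the former C–Br carbon only, which the borate traps as complex 16 and acid hydrolyses to the boronic acid (lithiation–borylation), fixing the future acyl position ortho and para to the two benzyloxy groups.

Step 9
Reactants: 12 S-(4-methylphenyl) (2S,3S)-2-[4-(benzyloxy)phenyl]-5-{3-[(4-methylphenyl)sulfanyl]-3-oxopropyl}-2,3-dihydro-1-benzofuran-3-carbothioate; 17 [2,4-bis(benzyloxy)phenyl]boronic acid (3 equiv)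
Product: 18 1-[2,4-bis(benzyloxy)phenyl]-3-[(2S,3S)-3-[2,4-bis(benzyloxy)benzoyl]-2-[4-(benzyloxy)phenyl]-2,3-dihydro-1-benzofuran-5-yl]propan-1-one
Conditions: Pd2(dba)3 (5 mol %), P(2-furyl)3 (20 mol %), Cu(O2C-2-C4H3S) (copper thiophene-2-carboxylate, 3.2 equiv), THF, 50 °C, argon
Reagents that add atoms: none
Why: Twofold Liebeskind–Srogl coupling, in which zerovalent palladium inserts into each C(acyl)–S bond, the monovalent copper carboxylate binds the thiolate and activates the boronic acid for transmetalation under neutral conditions, and reductive elimination gives both aryl ketones at once; without base the acidic C3–H and the β-aryloxy ketone unit should not be endangered and the trans relationship is kept.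

Step 10
Reactants: 18 1-[2,4-bis(benzyloxy)phenyl]-3-[(2S,3S)-3-[2,4-bis(benzyloxy)benzoyl]-2-[4-(benzyloxy)phenyl]-2,3-dihydro-1-benzofuran-5-yl]propan-1-one
Product: 19 1-(2,4-dihydroxyphenyl)-3-[(2S,3S)-3-(2,4-dihydroxybenzoyl)-2-(4-hydroxyphenyl)-2,3-dihydro-1-benzofuran-5-yl]propan-1-one
Conditions: H2 (1 atm), 10% Pd/C, EtOAc/MeOH, rt
Reagents that add atoms: none
Why: Hydrogenolysis of the five O-benzyl ethers under neutral conditions, in which acyclic benzyl aryl ethers should cleave far faster than the ring C2–O1 bond or the hydrogen-bonded 2-hydroxyaryl ketones, so that stopping after uptake of five equivalents should give the target with both stereocentres unchanged.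

**Compound list**

1 | 6-bromo-4H-chromen-4-one | O=c1ccoc2ccc(Br)cc12 | starting material
2 | (3-ethoxy-3-oxopropyl)zinc bromide | CCOC(=O)CC[Zn]Br | starting material
3 | ethyl 3-(4-oxo-4H-chromen-6-yl)propanoate | CCOC(=O)CCc1ccc2occc(=O)c2c1 | intermediate
4 | [4-(acetyloxy)phenyl]boronic acid | CC(=O)Oc1ccc(B(O)O)cc1 | starting material
5 | ethyl 3-[(2S)-2-[4-(acetyloxy)phenyl]-4-oxo-3,4-dihydro-2H-chromen-6-yl]propanoate | CCOC(=O)CCc1ccc2O[C@H](c3ccc(OC(C)=O)cc3)CC(=O)c2c1 | intermediate
6 | ethyl 3-[(2S)-2-[4-(acetyloxy)phenyl]-4-methoxy-2H-chromen-6-yl]propanoate (enol ether, formed in situ) | CCOC(=O)CCc1ccc2O[C@H](c3ccc(OC(C)=O)cc3)C=C(OC)c2c1 | intermediate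
7 | ethyl 3-[(2R,3R)-3-[acetoxy(phenyl)iodanyl]-2-[4-(acetyloxy)phenyl]-4,4-dimethoxy-3,4-dihydro-2H-chromen-6-yl]propanoate (2,3-trans adduct of trivalent iodine, formed in situ) | CCOC(=O)CCc1ccc2O[C@H](c3ccc(OC(C)=O)cc3)[C@@H](I(OC(C)=O)c3ccccc3)C(OC)(OC)c2c1 | intermediate
8 | ethyl 3-[(2S,3S)-2-[4-(acetyloxy)phenyl]-3-(methoxycarbonyl)-2,3-dihydro-1-benzofuran-5-yl]propanoate | CCOC(=O)CCc1ccc2c(c1)[C@H](C(=O)OC)[C@@H](c1ccc(OC(C)=O)cc1)O2 | intermediate
9 | ethyl 3-[(2S,3S)-2-(4-hydroxyphenyl)-3-(methoxycarbonyl)-2,3-dihydro-1-benzofuran-5-yl]propanoate (formed in situ) | CCOC(=O)CCc1ccc2c(c1)[C@H](C(=O)OC)[C@@H](c1ccc(O)cc1)O2 | intermediate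
10 | ethyl 3-[(2S,3S)-2-[4-(benzyloxy)phenyl]-3-(methoxycarbonyl)-2,3-dihydro-1-benzofuran-5-yl]propanoate | CCOC(=O)CCc1ccc2c(c1)[C@H](C(=O)OC)[C@@H](c1ccc(OCc3ccccc3)cc1)O2 | intermediate
11 | (2S,3S)-2-[4-(benzyloxy)phenyl]-5-(2-carboxyethyl)-2,3-dihydro-1-benzofuran-3-carboxylic acid | OC(=O)CCc1ccc2c(c1)[C@H](C(=O)O)[C@@H](c1ccc(OCc3ccccc3)cc1)O2 | intermediate
12 | S-(4-methylphenyl) (2S,3S)-2-[4-(benzyloxy)phenyl]-5-{3-[(4-methylphenyl)sulfanyl]-3-oxopropyl}-2,3-dihydro-1-benzofuran-3-carbothioate | Cc1ccc(SC(=O)CCc2ccc3c(c2)[C@H](C(=O)Sc2ccc(C)cc2)[C@@H](c2ccc(OCc4ccccc4)cc2)O3)cc1 | intermediate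
13 | 4-bromobenzene-1,3-diol | Oc1ccc(Br)c(O)c1 | starting material
14 | 2,4-bis(benzyloxy)-1-bromobenzene | Brc1ccc(OCc2ccccc2)cc1OCc1ccccc1 | intermediate
15 | [2,4-bis(benzyloxy)phenyl]lithium (formed in situ) | [Li]c1ccc(OCc2ccccc2)cc1OCc1ccccc1 | intermediate
16 | lithium [2,4-bis(benzyloxy)phenyl]tri(propan-2-yloxy)borate (formed in situ) | [Li+].CC(C)O[B-](OC(C)C)(OC(C)C)c1ccc(OCc2ccccc2)cc1OCc1ccccc1 | intermediate
17 | [2,4-bis(benzyloxy)phenyl]boronic acid | OB(O)c1ccc(OCc2ccccc2)cc1OCc1ccccc1 | intermediate
18 | 1-[2,4-bis(benzyloxy)phenyl]-3-[(2S,3S)-3-[2,4-bis(benzyloxy)benzoyl]-2-[4-(benzyloxy)phenyl]-2,3-dihydro-1-benzofuran-5-yl]propan-1-one | O=C(CCc1ccc2c(c1)[C@H](C(=O)c3ccc(OCc4ccccc4)cc3OCc3ccccc3)[C@@H](c3ccc(OCc4ccccc4)cc3)O2)c1ccc(OCc2ccccc2)cc1OCc1ccccc1 | intermediate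
19 | 1-(2,4-dihydroxyphenyl)-3-[(2S,3S)-3-(2,4-dihydroxybenzoyl)-2-(4-hydroxyphenyl)-2,3-dihydro-1-benzofuran-5-yl]propan-1-one | O=C(CCc1ccc2c(c1)[C@H](C(=O)c1ccc(O)cc1O)[C@@H](c1ccc(O)cc1)O2)c1ccc(O)cc1O | target

**Step count and risks**

Total step count: 10. Longest linear sequence: 8 (steps 1–6, 9 and 10); steps 7 and 8 make the boronic acid for the convergent step 9.

Steps most likely to fail:

1. Step 3 (key step). What may go wrong: migration of the C2 aryl group instead of C4a (1,2-shift towards an isoflavone), dehydrogenation to the flavone, or acid solvolysis of the aryl acetate followed by oxidation of the freed phenol. The fallback sets out from 5 and returns at 8, and contracts the ring by a Wolff rearrangement, in which the same aryl carbon C4a migrates to a carbene at C3. Flavanone 5 is C-acylated at C3 (LiN(SiMe3)2, CF3CO2CH2CF3, THF, −78 °C) to the 3-(trifluoroacetyl)flavanone F1. Detrifluoroacetylative diazo transfer (MsN3, Et3N, MeCN) then gives the 3-diazoflavanone F2. Irradiation at about 350 nm in MeOH gives the ring-contracted ketene F3, which methanol traps as 8 together with its cis epimer F4; DBU in toluene equilibrates F4 to trans 8.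

2. Step 9. What may go wrong: slow transmetalation or decarbonylation of the acylpalladium at the hindered, α-aryl C3 thioester, so that only the side-chain thioester couples. The fallback sets out from 11 and returns at 18: diacid 11 is converted (MeNHOMe·HCl, EDC·HCl, N-methylmorpholine, CH2Cl2) into the bis(N-methoxy-N-methylamide) F5. F5 is treated in THF at −78 °C with aryllithium 15, generated from 14 as in step 8, and quenched with aqueous NH4Cl, which should give 18 by way of the chelated tetrahedral adducts.

3. Step 10. What may go wrong: over-reduction, that is hydrogenolysis of the benzylic C2–O1 bond of the dihydrofuran or reduction of the aryl ketones before the last benzyl ether is gone. The fallback sets out from 18 and returns at 19 without any new compound (entry F0): Lewis-acid debenzylation with BCl3 and pentamethylbenzene as benzyl-cation scavenger in CH2Cl2 at −78 °C, which removes the benzyl groups without hydrogen.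

Further compounds
F1 | step 3 | ethyl 3-[(2S)-2-[4-(acetyloxy)phenyl]-4-oxo-3-(trifluoroacetyl)-3,4-dihydro-2H-chromen-6-yl]propanoate | CCOC(=O)CCc1ccc2O[C@H](c3ccc(OC(C)=O)cc3)C(C(=O)C(F)(F)F)C(=O)c2c1
F2 | step 3 | ethyl 3-[(2R)-2-[4-(acetyloxy)phenyl]-3-diazo-4-oxo-3,4-dihydro-2H-chromen-6-yl]propanoate (C2 arrangement of 5 retained) | CCOC(=O)CCc1ccc2O[C@H](c3ccc(OC(C)=O)cc3)C(=[N+]=[N-])C(=O)c2c1
F3 | step 3 | ethyl 3-[(2R)-2-[4-(acetyloxy)phenyl]-3-(oxomethylidene)-2,3-dihydro-1-benzofuran-5-yl]propanoate (C2 arrangement of 5 retained) | CCOC(=O)CCc1ccc2c(c1)C(=C=O)[C@@H](c1ccc(OC(C)=O)cc1)O2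
F4 | step 3 | ethyl 3-[(2S,3R)-2-[4-(acetyloxy)phenyl]-3-(methoxycarbonyl)-2,3-dihydro-1-benzofuran-5-yl]propanoate (cis epimer of 8) | CCOC(=O)CCc1ccc2c(c1)[C@@H](C(=O)OC)[C@@H](c1ccc(OC(C)=O)cc1)O2
F5 | step 9 | (2S,3S)-2-[4-(benzyloxy)phenyl]-N-methoxy-5-{3-[methoxy(methyl)amino]-3-oxopropyl}-N-methyl-2,3-dihydro-1-benzofuran-3-carboxamide | CON(C)C(=O)CCc1ccc2c(c1)[C@H](C(=O)N(C)OC)[C@@H](c1ccc(OCc3ccccc3)cc1)O2
F0 | step 10 | none | none
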